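## Analysis of the target

Target 28 is a 6,8-diprenylated 5,7,4'-trihydroxyflavone whose C3 and C2' are tied together by a CH2–CH–O bridge, so that the pyranone (ring C, fused to ring A) and the resorcinol-type ring B are both fused to a seven-membered oxepine (ring D). Flavone numbering is used for rings A, C and B; the bridge methylene is C9, the bridge methine C10, the carbinol carbon C11, and the ether oxygen links C10 to C2'. C10 is the only stereocentre, (R); it carries the aryl ether oxygen, C9 and the 2-hydroxypropan-2-yl group, and with no second centre to relay from, its configuration must come from the chiral pool or a reagent and then be kept. Ring A is hexasubstituted, but until ring C is closed its pattern (O, prenyl, O, prenyl, O, acyl) has a mirror plane through C7 and C4a, which makes the C5 and C8a oxygens equivalent. The sensitive groups are the two prenyl chains beside phenols (acid closes chromans, and quinone or halogen oxidants attack them when the phenols are free), the tertiary carbinol, and the C10 aryl ether, which is a β-leaving group for any carbanion at C9. The difficulty lies in closing the oxepine around a tetrasubstituted C2=C3 bond, placing two prenyl groups on ring A without isomers, and reaching the flavone oxidation level in their presence. The route rests on the C2=C3 bond itself: it is common to rings C and D, C3 is the α-carbon of the C4 ketone, and C2 is a ring B benzylic carbon at the aldehyde oxidation level. This bond is therefore the retron of an aldol condensation that closes ring D, after which the C8a hydroxyl is placed to close ring C on C2.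

## Retrosynthetic reasoning

28 ⇒ 27. No skeletal bond is cut. The three phenols are unmasked last, so that no free phenol sits beside a prenyl group during the base and oxidation steps; 27 carries them as MOM ethers.

27 ⇒ 26. The C2=C3 bond of the pyranone is traced back to the saturated C2–C3 bond of flavanone 26. The forward step is a dehydrogenation that must take hydride from C2 and a proton from C3 and nothing else.

26 ⇒ 25. The O1–C2 bond is cut (retro-oxa-Michael). This reveals the cyclic 2'-hydroxychalcone 25, in which the C8a hydroxyl faces the β-carbon of the enone. Closing ring C last allows ring A to be brought in as a simple aryl ketone.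

25 ⇒ 23. The C2=C3 bond is cut; this is the central disconnection. It is the only C–C bond of ring D that lies α to the carbonyl and ends on ring B, and cutting it removes ring D and the trisubstituted alkene together. It leaves keto aldehyde 23, in which C10 is remote from any acidifying group. The forward reaction has to enolise the ketone at C3 (its only α-position), close a seven-membered ring on a non-enolisable aldehyde, dehydrate, and leave the C10 aryl ether in place.

23 ⇒ 21. Two masks are put back: the aldehyde as a dimethyl acetal and the C8a hydroxyl as a MOM ether. This is the form in which the ketone can be made with an organometallic. The two ortho ethers of 21 are equivalent, so the unmasking only has to stop after one of them.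

21 ⇒ 18 + 11. The C4–C4a bond is cut. C4a is the last unsubstituted position of 18 and lies between two directing ethers, so the aryl anion is available by deprotonation. Lactone 11 acylates once only and sets the C11 carbinol free in the same event.

11 ⇒ 10 ⇒ 8. The lactone C–O bond is opened to hydroxy ester 10, and the two C11–CH3 bonds are cut back to methyl ester 8. The forward step is a double Grignard addition that must distinguish the activated α-aryloxy methyl ester from the shielded tert-butyl ester.

8 ⇒ 7 ⇒ 3 + 5. The acetal goes back to aldehyde 7, and the C10–O aryl ether bond is cut. A Mitsunobu etherification of phenol 5 with α-hydroxy ester 3 inverts (S) to (R), so the single stereocentre is set from the chiral pool at the start and at a position where inversion is reliable.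

3 ⇒ 2 ⇒ 1, and 5 ⇒ 4. Ester 3 comes from amino acid 1 by deamination with retention and esterification; phenol 5 comes from 4 by protection of the hydroxyl that is not chelated.

18 ⇒ 16 ⇒ 13 ⇒ 12. The two aryl–prenyl bonds are cut. Iterative ortho-metalation of tris-ether 13 and allylation with 14 place the prenyl groups one at a time; the symmetry of 13 and of 16 means no regioisomers can form.

## Alternatives that were turned down

Alternative 1: Ring A is built last by a Danheiser-type benzannulation instead of being brought in as a phloroglucinol.
- Disconnection: C5–C6, C7–C8 and C4a–C5 are cut. This leaves a 4-pyranone that already carries rings B and D and an α-diazo ketone on C8a (A1), plus the silyl ynol ether A3.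
- Forward key step: irradiation of A1 should trigger a Wolff rearrangement to the prenyl(pyranonyl)ketene A2. A2 and A3 combine by [2+2] cycloaddition (C5–C6 and C7–C8), the cyclobutenone opens, and 6π electrocyclisation onto C4a closes ring A to give phenol A4.
- For: every substituent of the hexasubstituted ring is placed by the mechanism, and the C5 hydroxyl and C7 silyl ether emerge differentiated. On this point the alternative is stronger than the chosen route, which has to cleave one of two equivalent MOM ethers selectively (step 12).
- Against:
  - The 2π component for the electrocyclisation is the C4a=C8a bond of a 4-pyranone, a cross-conjugated vinylogous ester with partial aromatic character, not a simple vinyl group.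
  - The 2-aryl-4-pyranone is a strong chromophore with photochemistry of its own, so clean photolysis of the diazo group is doubtful.
  - The ketene can also be intercepted by either prenyl double bond.
  - A1 needs rings B, C and D, the C10 centre, a protected carbinol and a diazo transfer before any carbon of ring A is present, which is longer than the whole sequence to 23.
- Comparison: the oxepine and the stereocentre still have to be made by other means, so the risk is moved to a late photochemical step without removing an earlier problem. The chosen strategy takes ring A from 12 in three steps using its symmetry and spends its risk on a classical condensation.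

Alternative 2: C4 is introduced as a one-carbon carbonyl unit between two preformed halves.
- Disconnection: C4a–C4 and C4–C3 are cut, giving the symmetric aryl iodide A5 and the chiral benzoxepin-5-one A6, in which rings B and D and C10 are complete.
- Forward key step: zerovalent palladium adds to the C–I bond of A5, carbonyl insertion gives an aroyl–palladium species, and C-acylation of the C3 enolate of A6 gives the 1,3-diketone A7 with ring C still open. Acid would then close ring C by cyclodehydration and remove the MOM groups.
- For: this is the most convergent of the four plans, and A7 is already at the flavone oxidation level, so neither the oxa-Michael step nor a dehydrogenation is needed. On the end game it is clearly stronger than the chosen route.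
- Against:
  - A5 is electron-rich and has two ortho substituents, so oxidative addition, insertion and above all the C–C bond-forming reductive elimination are hindered.
  - Direct (non-carbonylative) α-arylation and O-acylation of the enolate compete.
  - The free tertiary hydroxyl of A6 can capture the aroyl–palladium species (alkoxycarbonylation).
  - A6 needs a ring D closure of its own, so the seven-membered ring problem is only moved.
- Comparison: the chosen route forms the C2–C3 bond without a metal, at an unhindered aldehyde, and closes ring D in the same operation. What it gives up in oxidation level can be recovered: if step 15 fails, its intermediates can be diverted to the same diketone (it appears as F4 in the fallback for step 15).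

Alternative 3: The flavone core (rings A, C and B) is completed first and ring D is closed at C9–C10.
- Disconnection: C9–C10 is cut. The precursor A8 is a 3-(bromomethyl)flavone whose 2'-oxygen carries an acetyl group bound to a (4S)-4-benzyloxazolidinone.
- Forward key step: a hindered sodium amide base forms the chelated Z-enolate of A8, which displaces the bromide intramolecularly. This forms C9–C10, closes ring D and is meant to set C10 under control of the auxiliary, giving A9.
- For: the flavone oxidation level is secured early by classical chemistry, the bromide is an activated allylic-type electrophile, and the stereocentre would come from a well-understood auxiliary. In principle it is as strong as the chosen route on stereocontrol.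
- Against:
  - The facial bias of such enolates is established for free electrophiles. Here the electrophile is tethered through the α-oxygen and can probably reach only the face that the forming seven-membered ring allows, so the sense and level of induction cannot be predicted.
  - α-Aryloxyacetyl imide enolates fragment easily (ketene formation with loss of the auxiliary), and the bromomethyl pyranone is also a conjugate acceptor.
  - The bromomethyl group has to be introduced in the presence of two prenyl groups, which rules out radical bromination.
  - After ring closure the C10 acyl group must still become the dimethyl carbinol. That means removing the auxiliary and adding two methyl groups next to a pyranone carbonyl that itself reacts with organometallics, while C10 is an epimerisable α-aryloxy carbonyl centre.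
- Comparison: the chosen route fixes C10 and the carbinol at the stage of a small diester (steps 4 to 6), where chemoselectivity is simple, and C10 is never again α to a carbonyl group. The price is the late adjustment of oxidation level in steps 14 and 15.

Key step: step 13

Remark: hydroxy ketones 21, 22 and 23 are drawn open-chain; partial ring–chain tautomerism to the six-membered hemiketal (C11–O on C4) is assumed to be fast and without consequence, since steps 12 and 13 draw on the open form.
Remark: 24 and 26 are expected as diastereomer mixtures at C2 and C3; both centres are removed later, so their SMILES leave them undefined.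

## Route

Step 1
Reactants: 1 L-glutamic acid 5-tert-butyl ester
Product: 2 (2S)-5-tert-butoxy-2-hydroxy-5-oxopentanoic acid
Conditions: NaNO2, AcOH–H2O (1:4), 0 °C → rt
Reagents that add atoms: water, O
Why: Diazotisation of an α-amino acid with hydroxy-de-amination; participation of the neighbouring carboxylate makes the substitution a double inversion, so C2 is retained as (S), and the tert-butyl ester tolerates cold dilute acetic acid.

Step 2
Reactants: 2 (2S)-5-tert-butoxy-2-hydroxy-5-oxopentanoic acid
Product: 3 5-tert-butyl 1-methyl (2S)-2-hydroxypentanedioate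
Conditions: MeI, KHCO3, DMF, rt
Reagents that add atoms: iodomethane, CI
Why: SN2 O-alkylation of the carboxylate; hydrogen carbonate deprotonates only the acid, so the secondary hydroxyl is not methylated and the α-centre is not enolised.

Step 3
Reactants: 4 2,4-dihydroxybenzaldehyde
Product: 5 2-hydroxy-4-(methoxymethoxy)benzaldehyde
Conditions: MOMCl (1.05 equiv), K2CO3, acetone, 0 °C → rt
Reagents that add atoms: chloromethyl methyl ether, COCCl
Why: Williamson-type etherification; the 2-hydroxyl is hydrogen-bonded to the formyl group and less nucleophilic, so the 4-hydroxyl reacts selectively.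

Step 4
Reactants: 3 5-tert-butyl 1-methyl (2S)-2-hydroxypentanedioate; 5 2-hydroxy-4-(methoxymethoxy)benzaldehyde
Product: 7 5-tert-butyl 1-methyl (2R)-2-[2-formyl-5-(methoxymethoxy)phenoxy]pentanedioate, via oxyphosphonium salt 6 (not isolated)
Conditions: PPh3, DIAD, THF, 0 °C → rt
Reagents that add atoms: none
Why: Mitsunobu etherification; the acidic salicylaldehyde-type phenol displaces the phosphonium-activated hydroxyl of the α-hydroxy ester by SN2 with inversion, which sets the future C10 as (R); α-hydroxy esters are among the most reliable substrates for clean inversion.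

Step 5
Reactants: 7 aryloxy diester aldehyde
Product: 8 5-tert-butyl 1-methyl (2R)-2-[2-(dimethoxymethyl)-5-(methoxymethoxy)phenoxy]pentanedioate
Conditions: HC(OMe)3, MeOH, PPTS (5 mol %), rt; then Et3N
Reagents that add atoms: trimethyl orthoformate, COC(OC)OC; methanol, CO
Why: Acid-catalysed acetalisation; the electron-rich benzaldehyde forms its dimethyl acetal readily, while the aryl MOM ether and both esters are inert to PPTS at rt; the acetal masks the aldehyde for the organometallic steps 6 and 11.

Step 6
Reactants: 8 acetal diester
Product: 10 tert-butyl (4R)-4-[2-(dimethoxymethyl)-5-(methoxymethoxy)phenoxy]-5-hydroxy-5-methylhexanoate, via methyl ketone 9 (not isolated)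
Conditions: MeMgBr (2.3 equiv), THF, −78 → −20 °C; pH 7 buffer
Reagents that add atoms: methylmagnesium bromide, C[Mg]Br
Why: Double Grignard addition to an ester; the methyl ester is activated by the α-aryloxy group and the tert-butyl ester is shielded, and ketone 9 is more electrophilic than either ester so it goes on to the carbinol; low temperature keeps the magnesium alkoxide off the tert-butyl ester and avoids enolisation of 9 at the stereocentre.

Step 7
Reactants: 10 hydroxy tert-butyl ester
Product: 11 (5R)-5-[2-(dimethoxymethyl)-5-(methoxymethoxy)phenoxy]-6,6-dimethyloxan-2-one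
Conditions: NaH (1.1 equiv), THF, 0 °C → rt; AcOH (1.1 equiv)
Reagents that add atoms: none
Why: Base-induced lactonisation (intramolecular transesterification); the tertiary alkoxide adds to the ester carbonyl in a 6-exo-trig closure favoured by the gem-dimethyl group and tert-butoxide is expelled; no acid is present, so acetal and MOM ether survive, and the stereocentre is not involved.

Step 8
Reactants: 12 phloroglucinol
Product: 13 1,3,5-tris(methoxymethoxy)benzene
Conditions: NaH (3.5 equiv), MOMCl (3.5 equiv), DMF, 0 °C → rt
Reagents that add atoms: chloromethyl methyl ether, COCCl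
Why: Exhaustive O-alkylation of the phenoxides by a hard electrophile; the MOM groups then serve as ortho-directing groups for metalation.

Step 9
Reactants: 13 1,3,5-tris(methoxymethoxy)benzene; 14 prenyl bromide (1-bromo-3-methylbut-2-ene)
Product: 16 1,3,5-tris(methoxymethoxy)-2-(3-methylbut-2-en-1-yl)benzene, via aryllithium 15 (not isolated)
Conditions: n-BuLi (1.05 equiv), THF, 0 °C; then CuBr·SMe2 (10 mol %), 14, −78 °C → rt
Reagents that add atoms: none
Why: Directed ortho-metalation between two MOM ethers, then copper-assisted allylation of the aryllithium at the primary carbon of 14 (SN2); the three ring positions of 13 are equivalent, so only one product can form.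

Step 10
Reactants: 16 monoprenyl tris-MOM arene; 14 prenyl bromide
Product: 18 1,3,5-tris(methoxymethoxy)-2,4-bis(3-methylbut-2-en-1-yl)benzene, via aryllithium 17 (not isolated)
Conditions: n-BuLi (1.05 equiv), THF, 0 °C; then CuBr·SMe2 (10 mol %), 14, −78 °C → rt
Reagents that add atoms: none
Why: Second directed ortho-metalation and allylation; the two remaining ring hydrogens of 16 are equivalent and each lies between two MOM ethers, so ring lithiation should outrun deprotonation of the benzylic–allylic CH2 and a single diprenyl arene results.

Step 11
Reactants: 18 diprenyl tris-MOM arene; 11 δ-lactone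
Product: 21 (4R)-4-[2-(dimethoxymethyl)-5-(methoxymethoxy)phenoxy]-5-hydroxy-5-methyl-1-[2,4,6-tris(methoxymethoxy)-3,5-bis(3-methylbut-2-en-1-yl)phenyl]hexan-1-one, via aryllithium 19 (not isolated), via lithium lactolate 20 (not isolated)
Conditions: 18 (1.3 equiv), n-BuLi, THF, 0 °C; then 11, −78 → −40 °C; aq. NaHCO3
Reagents that add atoms: none
Why: Directed ortho-metalation at the last ring hydrogen and acylation of the aryllithium by the δ-lactone; the tetrahedral lactolate 20, held by the flanking MOM oxygens, does not collapse before the quench, so a second addition is excluded, and the quench releases the aryl ketone with the C11 carbinol already free; the basic work-up keeps the acetal.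

Step 12
Reactants: 21 tris-MOM acetal ketone
Product: 23 2-{[(3R)-6-[2-hydroxy-4,6-bis(methoxymethoxy)-3,5-bis(3-methylbut-2-en-1-yl)phenyl]-2-hydroxy-2-methyl-6-oxohexan-3-yl]oxy}-4-(methoxymethoxy)benzaldehyde, via keto aldehyde 22 (not isolated)
Conditions: 1 M aq. HCl, THF, 0 °C → rt, stopped at mono-cleavage
Reagents that add atoms: water, O
Why: Acid hydrolysis in two stages of different rate: the benzylic dimethyl acetal on the electron-rich ring goes first (22), then one of the two equivalent MOM ethers ortho to the aryl ketone is cleaved with carbonyl assistance; the new hydroxyl is then locked in a hydrogen bond to the ketone, so the second ortho ether, the hindered C7 ether and the ring B ether react only at the ordinary slow rate.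

Step 13
Reactants: 23 keto aldehyde with free C8a hydroxyl
Product: 25 [(2R)-2-(2-hydroxypropan-2-yl)-8-(methoxymethoxy)-2,3-dihydro-1-benzoxepin-4-yl][2-hydroxy-4,6-bis(methoxymethoxy)-3,5-bis(3-methylbut-2-en-1-yl)phenyl]methanone, via aldol adduct 24 (not isolated)
Conditions: piperidine (0.3 equiv), AcOH (0.3 equiv), toluene (0.01 M), 4 Å MS, 70 °C
Reagents that add atoms: none
Why: Intramolecular Claisen–Schmidt (crossed aldol) condensation: the piperidinium acetate buffer enolises the aryl ketone toward C3, its only α-position, and the aldehyde has no α-hydrogen, so it can only be the acceptor and a single condensation product is possible. The enol adds to the formyl carbon in a 7-(enolexo)-exo-trig closure that forms C2–C3 and ring D, helped by the ortho-phenylene ether, which already holds three of the seven ring atoms in one plane; this gives aldol 24, which loses its C2 hydroxyl by E1cB elimination to the enone conjugated with ring B. The closest known reaction types are the amine-mediated condensation of 2'-hydroxyaryl ketones with aromatic aldehydes and the ring-closing Claisen–Schmidt condensation of 2-formylaryl ethers to 2,3-dihydro-1-benzoxepines. No stereocentre is created in 25: the two centres of 24 (C2, C3) vanish on dehydration, and C10 has no acidic hydrogen, so it stays (R). The double bond is endocyclic in a seven-membered ring and therefore cis within the ring, which places ring B trans to the carbonyl as in an (E)-chalcone. Two selectivities are needed: ring closure over intermolecular aldol, secured by high dilution, and condensation without opening of ring D, secured by the weak buffer, which does not remove the only cross-conjugatively activated C9 hydrogens next to the C10 aryloxide. Any 26 that forms in the same flask by onward closure of the free C8a hydroxyl is harmless, since step 14 takes all material to 26.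

Step 14
Reactants: 25 cyclic 2'-hydroxychalcone
Product: 26 (10R)-5,7,4'-tris(methoxymethoxy)-6,8-diprenylflavanone bridged from C3 through C9H2–C10H(CMe2OH)–O to C2' (2,3-dihydro-27; mixture at C2 and C3)
Conditions: NaOAc, EtOH, reflux
Reagents that add atoms: none
Why: Intramolecular oxa-Michael addition (chalcone–flavanone isomerisation), a 6-endo-trig closure of O1–C2 that forms ring C; the C5 MOM ether ortho to the ketone destabilises the open chalcone and drives the equilibrium to the flavanone; the new centres C2 and C3 need no control because both become sp2 in step 15.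

Step 15
Reactants: 26 flavanone
Product: 27 5,7,4'-tris-O-(methoxymethyl) ether of 28
Conditions: DDQ (1.5 equiv), 1,4-dioxane, 90 °C
Reagents that add atoms: none
Why: Quinone dehydrogenation of a flavanone; hydride leaves from C2, where the positive charge is stabilised by O1 and by the 2',4'-dioxygenated ring B, and the only proton that can then be lost to give a stable alkene is H3, so the double bond forms between C2 and C3; all phenols are capped, so the prenyl groups are not drawn into chromene formation, and C10 is untouched.

Step 16
Reactants: 27 tris-MOM flavone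
Product: 28 CNP0328977.2, (10R)-5,7,4'-trihydroxy-6,8-bis(3-methylbut-2-en-1-yl)flavone bridged from C3 through C9H2–C10H[C(CH3)2OH]–O to C2'
Conditions: 3 M aq. HCl, MeOH, 40 °C
Reagents that add atoms: none
Why: Acid-catalysed cleavage of the three MOM acetals; short exposure at mild temperature is chosen because the liberated C5 and C7 hydroxyls flank the prenyl groups and prolonged acid would close chromans; the C11 carbinol does not ionise readily because the cation would sit next to the C10 oxygen.

## Compound list

1 | L-glutamic acid 5-tert-butyl ester | N[C@@H](CCC(=O)OC(C)(C)C)C(=O)O | starting material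
2 | (2S)-5-tert-butoxy-2-hydroxy-5-oxopentanoic acid | O[C@@H](CCC(=O)OC(C)(C)C)C(=O)O | intermediate
3 | 5-tert-butyl 1-methyl (2S)-2-hydroxypentanedioate | COC(=O)[C@H](CCC(=O)OC(C)(C)C)O | intermediate
4 | 2,4-dihydroxybenzaldehyde | O=Cc1ccc(O)cc1O | starting material
5 | 2-hydroxy-4-(methoxymethoxy)benzaldehyde | O=Cc1ccc(OCOC)cc1O | intermediate
6 | oxyphosphonium salt of 3 with the phenoxide of 5 | COC(=O)[C@H](CCC(=O)OC(C)(C)C)O[P+](c1ccccc1)(c1ccccc1)c1ccccc1.[O-]c1cc(OCOC)ccc1C=O | intermediate (not isolated)
7 | 5-tert-butyl 1-methyl (2R)-2-[2-formyl-5-(methoxymethoxy)phenoxy]pentanedioate | COC(=O)[C@@H](CCC(=O)OC(C)(C)C)Oc1cc(OCOC)ccc1C=O | intermediate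
8 | 5-tert-butyl 1-methyl (2R)-2-[2-(dimethoxymethyl)-5-(methoxymethoxy)phenoxy]pentanedioate | COC(=O)[C@@H](CCC(=O)OC(C)(C)C)Oc1cc(OCOC)ccc1C(OC)OC | intermediate
9 | tert-butyl (4R)-4-[2-(dimethoxymethyl)-5-(methoxymethoxy)phenoxy]-5-oxohexanoate | CC(=O)[C@@H](CCC(=O)OC(C)(C)C)Oc1cc(OCOC)ccc1C(OC)OC | intermediate (not isolated)
10 | tert-butyl (4R)-4-[2-(dimethoxymethyl)-5-(methoxymethoxy)phenoxy]-5-hydroxy-5-methylhexanoate | CC(C)(O)[C@@H](CCC(=O)OC(C)(C)C)Oc1cc(OCOC)ccc1C(OC)OC | intermediate
11 | (5R)-5-[2-(dimethoxymethyl)-5-(methoxymethoxy)phenoxy]-6,6-dimethyloxan-2-one | CC1(C)OC(=O)CC[C@H]1Oc1cc(OCOC)ccc1C(OC)OC | intermediate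
12 | phloroglucinol | Oc1cc(O)cc(O)c1 | starting material
13 | 1,3,5-tris(methoxymethoxy)benzene | COCOc1cc(OCOC)cc(OCOC)c1 | intermediate
14 | prenyl bromide (1-bromo-3-methylbut-2-ene) | CC(C)=CCBr | starting material
15 | [2,4,6-tris(methoxymethoxy)phenyl]lithium | [Li]c1c(OCOC)cc(OCOC)cc1OCOC | intermediate (not isolated)
16 | 1,3,5-tris(methoxymethoxy)-2-(3-methylbut-2-en-1-yl)benzene | CC(C)=CCc1c(OCOC)cc(OCOC)cc1OCOC | intermediate
17 | [2,4,6-tris(methoxymethoxy)-3-(3-methylbut-2-en-1-yl)phenyl]lithium | [Li]c1c(OCOC)cc(OCOC)c(CC=C(C)C)c1OCOC | intermediate (not isolated)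
18 | 1,3,5-tris(methoxymethoxy)-2,4-bis(3-methylbut-2-en-1-yl)benzene | CC(C)=CCc1c(OCOC)cc(OCOC)c(CC=C(C)C)c1OCOC | intermediate
19 | [2,4,6-tris(methoxymethoxy)-3,5-bis(3-methylbut-2-en-1-yl)phenyl]lithium | [Li]c1c(OCOC)c(CC=C(C)C)c(OCOC)c(CC=C(C)C)c1OCOC | intermediate (not isolated)
20 | lithium (5R)-2-aryl-5-aryloxy-6,6-dimethyloxan-2-olate (aryl = ring A of 19, aryloxy as in 11; C2 epimers) | [Li+].[O-]C1(c2c(OCOC)c(CC=C(C)C)c(OCOC)c(CC=C(C)C)c2OCOC)CC[C@@H](Oc2cc(OCOC)ccc2C(OC)OC)C(C)(C)O1 | intermediate (not isolated)
21 | (4R)-4-[2-(dimethoxymethyl)-5-(methoxymethoxy)phenoxy]-5-hydroxy-5-methyl-1-[2,4,6-tris(methoxymethoxy)-3,5-bis(3-methylbut-2-en-1-yl)phenyl]hexan-1-one | CC(C)=CCc1c(OCOC)c(CC=C(C)C)c(OCOC)c(C(=O)CC[C@H](C(C)(C)O)Oc2cc(OCOC)ccc2C(OC)OC)c1OCOC | intermediate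
22 | 2-{[(3R)-2-hydroxy-2-methyl-6-oxo-6-[2,4,6-tris(methoxymethoxy)-3,5-bis(3-methylbut-2-en-1-yl)phenyl]hexan-3-yl]oxy}-4-(methoxymethoxy)benzaldehyde | CC(C)=CCc1c(OCOC)c(CC=C(C)C)c(OCOC)c(C(=O)CC[C@H](C(C)(C)O)Oc2cc(OCOC)ccc2C=O)c1OCOC | intermediate (not isolated)
23 | 2-{[(3R)-6-[2-hydroxy-4,6-bis(methoxymethoxy)-3,5-bis(3-methylbut-2-en-1-yl)phenyl]-2-hydroxy-2-methyl-6-oxohexan-3-yl]oxy}-4-(methoxymethoxy)benzaldehyde | CC(C)=CCc1c(OCOC)c(CC=C(C)C)c(O)c(C(=O)CC[C@H](C(C)(C)O)Oc2cc(OCOC)ccc2C=O)c1OCOC | intermediate
24 | [(2R)-5-hydroxy-2-(2-hydroxypropan-2-yl)-8-(methoxymethoxy)-2,3,4,5-tetrahydro-1-benzoxepin-4-yl][2-hydroxy-4,6-bis(methoxymethoxy)-3,5-bis(3-methylbut-2-en-1-yl)phenyl]methanone (mixture at benzoxepine C4 and C5) | CC(C)=CCc1c(OCOC)c(CC=C(C)C)c(O)c(C(=O)C2C[C@H](C(C)(C)O)Oc3cc(OCOC)ccc3C2O)c1OCOC | intermediate (not isolated)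
25 | [(2R)-2-(2-hydroxypropan-2-yl)-8-(methoxymethoxy)-2,3-dihydro-1-benzoxepin-4-yl][2-hydroxy-4,6-bis(methoxymethoxy)-3,5-bis(3-methylbut-2-en-1-yl)phenyl]methanone | CC(C)=CCc1c(OCOC)c(CC=C(C)C)c(O)c(C(=O)C2=Cc3ccc(OCOC)cc3O[C@@H](C(C)(C)O)C2)c1OCOC | intermediate
26 | (10R)-5,7,4'-tris(methoxymethoxy)-6,8-diprenylflavanone bridged C3–C9H2–C10H(CMe2OH)–O–C2' (mixture at C2 and C3) | CC(C)=CCc1c(OCOC)c(CC=C(C)C)c2c(c1OCOC)C(=O)C1C[C@H](C(C)(C)O)Oc3cc(OCOC)ccc3C1O2 | intermediate
27 | 5,7,4'-tris-O-(methoxymethyl) ether of 28 | CC(C)=CCc1c(OCOC)c(CC=C(C)C)c2oc3c(c(=O)c2c1OCOC)C[C@H](C(C)(C)O)Oc1cc(OCOC)ccc1-3 | intermediate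
28 | CNP0328977.2, (10R)-5,7,4'-trihydroxy-6,8-diprenylflavone bridged C3–C9H2–C10H[C(CH3)2OH]–O–C2' | CC(C)=CCc1c(O)c(CC=C(C)C)c2oc3c(c(=O)c2c1O)C[C@H](C(C)(C)O)Oc1cc(O)ccc1-3 | target

## Step count and least certain steps

Total step count: 16. Longest linear sequence: 12 steps from 1 (steps 1, 2, 4, 5, 6, 7, 11, 12, 13, 14, 15, 16).

Step 13 (key step). The most likely failure is slow or incomplete enolisation of the hindered, weakly acidic aryl ketone under the weak buffer, so that starting material persists or intermolecular condensation takes over. Forcing the reaction with stronger base invites deprotonation at C9 and β-elimination of the C10 aryloxide, which opens ring D. The fallback sets out from 21 and returns at 25. Only the acetal of 21 is hydrolysed (PPTS, wet acetone, rt) and 22 is isolated. The ketone of 22 is enolised stoichiometrically as its boron enolate (Bu2BOTf, i-Pr2NEt, CH2Cl2, −78 → 0 °C), which adds to the tethered aldehyde to give the tris-MOM aldol adduct F1. Dehydration is then done as a separate operation through the mesylate (MsCl, Et3N, 0 °C, then DBU) to the tris-MOM cyclic chalcone F2. One ortho MOM ether is then removed with dilute acid as in step 12, which gives 25.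

Step 12. The rate difference between the carbonyl-assisted ortho MOM ether and the other three is one of degree, so cleavage may run on to the second ortho ether or the ring B ether, or stop short. The fallback sets out from 21 and returns at 23. All four MOM ethers and the acetal are cleaved (3 M HCl, MeOH, rt) to the tetraphenol keto aldehyde F3. Re-protection with MOMCl (3 equiv) and K2CO3 in acetone then caps every phenol except the one chelated to the ketone, by the same principle as step 3, which gives 23.

Step 15. Hydride abstraction may occur at the benzylic–allylic CH2 of a prenyl group instead of at C2, or the 2,3-disubstituted flavanone may react so slowly that prolonged heating degrades the material. The fallback avoids dehydrogenation altogether; it sets out from 22 (isolated as in the fallback for step 13) and returns at 28. The aldol adduct F1 is oxidised at its benzylic alcohol (Dess–Martin periodinane, NaHCO3, CH2Cl2) to the 1,3-diketone F4, which is the same compound as A7. Treatment with 3 M HCl in MeOH removes the MOM ethers, lets either of the two equivalent ortho hydroxyls add to the ring B ketone, and dehydrates the hemiketal, so that the flavone forms at its final oxidation level and 28 is reached directly.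

Step 11. Proton transfer from the α-CH2 of the lactone to the hindered aryllithium (enolisation instead of addition) would return both partners, and lateral lithiation of a prenyl CH2 could lower the titre of 19. The fallback sets out from 11 and returns at 21. Lactone 11 is reduced to lactol F5 (i-Bu2AlH, CH2Cl2, −78 °C). Aryllithium 19 (2.2 equiv) adds to the open hydroxy aldehyde form to give diol F6, and the benzylic secondary alcohol is oxidised (MnO2, CH2Cl2) to 21.

Step 7. The transesterification between two tertiary alkoxides may not go to completion, and the alkoxide may start Claisen-type self-condensation of the lactone. The fallback sets out from 10 and returns at 11. The tert-butyl ester is reduced (LiAlH4, THF, 0 °C) to diol F7, and oxidative lactonisation ((n-Pr4N)RuO4 cat., NMO, 4 Å MS, CH2Cl2) through the lactol gives 11 under neutral conditions.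

## Further compounds

F1 | step 13 | tris-MOM aldol adduct, [(2R)-5-hydroxy-2-(2-hydroxypropan-2-yl)-8-(methoxymethoxy)-2,3,4,5-tetrahydro-1-benzoxepin-4-yl][2,4,6-tris(methoxymethoxy)-3,5-bis(3-methylbut-2-en-1-yl)phenyl]methanone | CC(C)=CCc1c(OCOC)c(CC=C(C)C)c(OCOC)c(C(=O)C2C[C@H](C(C)(C)O)Oc3cc(OCOC)ccc3C2O)c1OCOC
F2 | step 13 | tris-MOM cyclic chalcone, [(2R)-2-(2-hydroxypropan-2-yl)-8-(methoxymethoxy)-2,3-dihydro-1-benzoxepin-4-yl][2,4,6-tris(methoxymethoxy)-3,5-bis(3-methylbut-2-en-1-yl)phenyl]methanone | CC(C)=CCc1c(OCOC)c(CC=C(C)C)c(OCOC)c(C(=O)C2=Cc3ccc(OCOC)cc3O[C@@H](C(C)(C)O)C2)c1OCOC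
F3 | step 12 | tetraphenol keto aldehyde, 2-{[(3R)-2-hydroxy-2-methyl-6-oxo-6-[2,4,6-trihydroxy-3,5-bis(3-methylbut-2-en-1-yl)phenyl]hexan-3-yl]oxy}-4-hydroxybenzaldehyde | CC(C)=CCc1c(O)c(CC=C(C)C)c(O)c(C(=O)CC[C@H](C(C)(C)O)Oc2cc(O)ccc2C=O)c1O
F4 | step 15 | 1,3-diketone, (2R)-2-(2-hydroxypropan-2-yl)-8-(methoxymethoxy)-4-[2,4,6-tris(methoxymethoxy)-3,5-bis(3-methylbut-2-en-1-yl)benzoyl]-3,4-dihydro-1-benzoxepin-5(2H)-one | CC(C)=CCc1c(OCOC)c(CC=C(C)C)c(OCOC)c(C(=O)C2C[C@H](C(C)(C)O)Oc3cc(OCOC)ccc3C2=O)c1OCOC
F5 | step 11 | lactol, (5R)-5-[2-(dimethoxymethyl)-5-(methoxymethoxy)phenoxy]-6,6-dimethyloxan-2-ol (anomers) | CC1(C)OC(O)CC[C@H]1Oc1cc(OCOC)ccc1C(OC)OC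
F6 | step 11 | diol, (4R)-4-[2-(dimethoxymethyl)-5-(methoxymethoxy)phenoxy]-5-methyl-1-[2,4,6-tris(methoxymethoxy)-3,5-bis(3-methylbut-2-en-1-yl)phenyl]hexane-1,5-diol (C1 epimers) | CC(C)=CCc1c(OCOC)c(CC=C(C)C)c(OCOC)c(C(O)CC[C@H](C(C)(C)O)Oc2cc(OCOC)ccc2C(OC)OC)c1OCOC
F7 | step 7 | diol, (4R)-4-[2-(dimethoxymethyl)-5-(methoxymethoxy)phenoxy]-5-methylhexane-1,5-diol | CC(C)(O)[C@@H](CCCO)Oc1cc(OCOC)ccc1C(OC)OC
A1 | alternative 1 | 4-pyranone diazo ketone: tricyclic pyranone with rings B and D, (10R), 4'-MOM ether, C11 triethylsilyl ether, 2-diazo-5-methylhex-4-enoyl group on C8a | CC(C)=CCC(=[N+]=[N-])C(=O)c1cc(=O)c2c(o1)-c1ccc(OCOC)cc1O[C@@H](C(C)(C)O[Si](CC)(CC)CC)C2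
A2 | alternative 1 | prenyl(pyranonyl)ketene formed from A1 by Wolff rearrangement | CC(C)=CCC(=C=O)c1cc(=O)c2c(o1)-c1ccc(OCOC)cc1O[C@@H](C(C)(C)O[Si](CC)(CC)CC)C2
A3 | alternative 1 | triisopropyl[(5-methylhex-4-en-1-yn-1-yl)oxy]silane | CC(C)=CCC#CO[Si](C(C)C)(C(C)C)C(C)C
A4 | alternative 1 | 5-hydroxy-7-(triisopropylsilyloxy)-6,8-diprenyl pentacycle, 4'-MOM ether, C11 triethylsilyl ether | CC(C)=CCc1c(O[Si](C(C)C)(C(C)C)C(C)C)c(CC=C(C)C)c2oc3c(c(=O)c2c1O)C[C@H](C(C)(C)O[Si](CC)(CC)CC)Oc1cc(OCOC)ccc1-3
A5 | alternative 2 | 1-iodo-2,4,6-tris(methoxymethoxy)-3,5-bis(3-methylbut-2-en-1-yl)benzene | CC(C)=CCc1c(OCOC)c(CC=C(C)C)c(OCOC)c(I)c1OCOC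
A6 | alternative 2 | (2R)-2-(2-hydroxypropan-2-yl)-8-(methoxymethoxy)-3,4-dihydro-1-benzoxepin-5(2H)-one | O=C1CC[C@H](C(C)(C)O)Oc2cc(OCOC)ccc21
A7 | alternative 2 | MOM-protected 4-aroyl-benzoxepin-5-one (1,3-diketone, ring C open) | CC(C)=CCc1c(OCOC)c(CC=C(C)C)c(OCOC)c(C(=O)C2C[C@H](C(C)(C)O)Oc3cc(OCOC)ccc3C2=O)c1OCOC
A8 | alternative 3 | 3-(bromomethyl)-5,7-bis(methoxymethoxy)-6,8-diprenylflavone with 4'-OMOM and 2'-OCH2C(=O)-[(4S)-4-benzyl-2-oxo-1,3-oxazolidin-3-yl] | CC(C)=CCc1c(OCOC)c(CC=C(C)C)c2oc(-c3ccc(OCOC)cc3OCC(=O)N3C(=O)OC[C@@H]3Cc3ccccc3)c(CBr)c(=O)c2c1OCOC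
A9 | alternative 3 | tris-MOM pentacycle with C10 bearing the acyl (4S)-4-benzyloxazolidinone in place of the carbinol | CC(C)=CCc1c(OCOC)c(CC=C(C)C)c2oc3c(c(=O)c2c1OCOC)C[C@H](C(=O)N2C(=O)OC[C@@H]2Cc2ccccc2)Oc1cc(OCOC)ccc1-3
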